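**Plan**
1. The target is read as imbricatolic acid 15-formate (labdane numbering). The retrosynthesis removes the formate, turns C8=C17 with 9α-H back into a C17-silyl Δ8 allylsilane, and adds a temporary carboxyl carbon C6' on C6β that is tied to C19 as a six-membered anhydride.
2. Further cuts: C5–C10 and C6–C7 together (ring B from the diene C7=C8–C9=C10 and the dienophile C5=C6, ring A through the tether C1–C3), then C1–C10 (B-alkyl Suzuki–Miyaura), C9–C11 (acetoacetate alkylation) and C4–C3/C4–C18 (malate alkylations).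
3. Enabling feature: ring B has an unsubstituted C5–C6 edge opposite the C8 exocyclic methylene (a diene retron), and the axial C19 carboxyl on C4 is 1,3-diaxial to C6β. A temporary ring C4–C19–O–C6'–C6–C5 can therefore activate C5=C6 and hold C19 cis to C6.
4. Forward order: fragment 1 (diene plus side chain) from (S)-citronellol and methyl acetoacetate; fragment 2 (dienophile) from dimethyl (S)-malate; union; anhydride formation; one cycloaddition closes rings A and B; C6' is excised; the allylsilane is unmasked.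
5. Stereochemistry: C13 from (S)-citronellol; C4 from the Fráter–Seebach dialkylation of (S)-malate; C5 and C10 relayed from C4 in the cycloaddition; C9 by axial protodesilylation.

Key step: step 14

Remark: labdane numbering is used for all intermediates (C1–C10 decalin, C11–C16 side chain, C17 on C8, C18/C19 on C4, C20 on C10); C6' is the temporary carboxyl carbon on C6.

Step 1
Reactants: 1 (S)-citronellol
Product: 2 tert-butyl{[(3S)-3,7-dimethyloct-6-en-1-yl]oxy}dimethylsilane
Conditions: TBSCl, imidazole, DMF, rt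
Reagents that add atoms: tert-butyldimethylsilyl chloride, CC(C)(C)[Si](C)(C)Cl
Why: Routine silylation of a primary alcohol; the C13 stereocentre is carried in from the chiral pool.

Step 2
Reactants: 2 tert-butyl{[(3S)-3,7-dimethyloct-6-en-1-yl]oxy}dimethylsilane
Product: 3 (4S)-6-[(tert-butyldimethylsilyl)oxy]-4-methylhexanoic acid
Conditions: RuCl3·xH2O (2 mol %), NaIO4 (4 equiv), CCl4/MeCN/H2O, rt
Reagents that add atoms: sodium periodate, [Na+].[O-]I(=O)(=O)=O; water, O
Why: RuO4-catalysed oxidative cleavage of the trisubstituted alkene should give the acid and acetone directly, without touching the remote stereocentre.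

Step 3
Reactants: 3 (4S)-6-[(tert-butyldimethylsilyl)oxy]-4-methylhexanoic acid
Product: 4 tert-butyl{[(3R)-5-iodo-3-methylpentyl]oxy}dimethylsilane
Conditions: PhI(OAc)2, I2, cyclohexane, hν (tungsten lamp), 40 °C
Reagents that add atoms: iodine, II
Why: Hunsdiecker-type iododecarboxylation through the acyl hypoiodite (homolysis, loss of CO2, iodine-atom transfer) shortens the chain by one carbon; the descriptor changes to R only because the CIP priorities change.

Step 4
Reactants: 4 tert-butyl{[(3R)-5-iodo-3-methylpentyl]oxy}dimethylsilane; 5 methyl acetoacetate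
Product: 6 methyl (5S)-2-acetyl-7-[(tert-butyldimethylsilyl)oxy]-5-methylheptanoate (mixture of C2 epimers)
Conditions: NaH, 5 (2 equiv), THF/DMF, 0 → 60 °C
Reagents that add atoms: none
Why: Classical C-alkylation of the acetoacetate enolate with a primary iodide forms C9–C11; the epimeric centre becomes sp2 in the next step.

Step 5
Reactants: 6 methyl (5S)-2-acetyl-7-[(tert-butyldimethylsilyl)oxy]-5-methylheptanoate
Product: 7 methyl (2E)-2-{(3S)-5-[(tert-butyldimethylsilyl)oxy]-3-methylpentyl}-3-{[(trifluoromethyl)sulfonyl]oxy}but-2-enoate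
Conditions: Tf2O, aqueous Me4NOH, toluene, 5 °C
Reagents that add atoms: trifluoromethanesulfonic anhydride, O=S(=O)(OS(=O)(=O)C(F)(F)F)C(F)(F)F
Why: The non-chelated ammonium enolate should adopt the dipole-minimised geometry with the enolate oxygen anti to the ester, so O-triflation is expected to give the (E)-enol triflate (triflate trans to CO2Me, methyl cis), which is the stereocomplementary enol sulfonylation known for β-keto esters.

Step 6
Reactants: 7 methyl (2E)-2-{(3S)-5-[(tert-butyldimethylsilyl)oxy]-3-methylpentyl}-3-{[(trifluoromethyl)sulfonyl]oxy}but-2-enoate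
Product: 9 (2E)-3-{(3S)-5-[(tert-butyldimethylsilyl)oxy]-3-methylpentyl}-4-[(trimethylsilyl)methyl]penta-2,4-dien-2-yl trifluoromethanesulfonate, via bis(silylmethyl)carbinol 8 (not isolated)
Conditions: Me3SiCH2MgCl (4 equiv), CeCl3, THF, −78 → 0 °C; then SiO2, CH2Cl2, rt
Reagents that add atoms: (trimethylsilyl)methylmagnesium chloride, C[Si](C)(C)C[Mg]Cl
Why: The weakly basic organocerium reagent should add twice to the hindered ester while sparing the vinyl triflate, and acid-promoted Peterson elimination of the resulting carbinol on silica gives the 2-(silylmethyl)diene with the C9=C10 geometry unchanged.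

Step 7
Reactants: 10 dimethyl (S)-malate
Product: 11 dimethyl (2S,3R)-2-hydroxy-3-(prop-2-en-1-yl)butanedioate
Conditions: LDA (2.2 equiv), THF, −78 → −20 °C; allyl bromide, −78 → 0 °C
Reagents that add atoms: allyl bromide, C=CCBr
Why: Fráter–Seebach alkylation of the lithium-chelated alkoxide enolate, in which the electrophile enters anti to the ester on the carbinol carbon, should give the (2S,3R) product.

Step 8
Reactants: 11 dimethyl (2S,3R)-2-hydroxy-3-(prop-2-en-1-yl)butanedioate
Product: 12 dimethyl (2S,3S)-2-hydroxy-3-methyl-3-(prop-2-en-1-yl)butanedioate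
Conditions: LDA (2.2 equiv), THF/DMPU, −78 → −20 °C; MeI
Reagents that add atoms: iodomethane, CI
Why: A second Fráter–Seebach alkylation of the now tetrasubstituted chelated enolate should again take the electrophile on the face anti to the carbinol ester, so the order allyl-then-methyl fixes the quaternary centre (later C4) in the required sense.

Step 9
Reactants: 12 dimethyl (2S,3S)-2-hydroxy-3-methyl-3-(prop-2-en-1-yl)butanedioate
Product: 13 (2S,3S)-2-hydroxy-3-(methoxycarbonyl)-3-methylhex-5-enoic acid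
Conditions: KOH (1.0 equiv), MeOH/H2O, 0 °C; then HCl to pH 2
Reagents that add atoms: potassium hydroxide, [K+].[OH-]
Why: The α-hydroxy ester is activated and unhindered whereas the other ester is neopentyl-type, so mono-saponification should be chemoselective.

Step 10
Reactants: 13 (2S,3S)-2-hydroxy-3-(methoxycarbonyl)-3-methylhex-5-enoic acid
Product: 14 methyl (2S)-2-formyl-2-methylpent-4-enoate
Conditions: Pb(OAc)4, CH2Cl2, 0 °C
Reagents that add atoms: none
Why: Oxidative decarboxylation of the α-hydroxy acid gives the aldehyde (later C5); the quaternary centre has no α-hydrogen and cannot epimerise.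

Step 11
Reactants: 14 methyl (2S)-2-formyl-2-methylpent-4-enoate
Product: 15 dimethyl (2Z,4S)-4-methyl-4-(prop-2-en-1-yl)pent-2-enedioate
Conditions: (CF3CH2O)2P(O)CH2CO2Me, KHMDS, 18-crown-6, THF, −78 °C
Reagents that add atoms: methyl bis(2,2,2-trifluoroethyl)phosphonoacetate, COC(=O)CP(=O)(OCC(F)(F)F)OCC(F)(F)F
Why: Still–Gennari olefination of the non-enolisable aldehyde should give the (Z)-enoate, placing the two carboxyl carbons (C19 and C6') cis as needed for the later anhydride.

Step 12
Reactants: 15 dimethyl (2Z,4S)-4-methyl-4-(prop-2-en-1-yl)pent-2-enedioate; 9 (2E)-3-{(3S)-5-[(tert-butyldimethylsilyl)oxy]-3-methylpentyl}-4-[(trimethylsilyl)methyl]penta-2,4-dien-2-yl trifluoromethanesulfonate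
Product: 17 dimethyl (2Z,4S)-4-[(4E)-5-{(3S)-5-[(tert-butyldimethylsilyl)oxy]-3-methylpentyl}-4-methyl-6-[(trimethylsilyl)methyl]hepta-4,6-dien-1-yl]-4-methylpent-2-enedioate, via B-alkyl-9-BBN adduct 16 (not isolated)
Conditions: 9-BBN-H, THF, 0 °C → rt; then 9, PdCl2(dppf) (5 mol %), AsPh3, Cs2CO3, DMF/THF/H2O, rt → 45 °C
Reagents that add atoms: none
Why: 9-BBN should hydroborate only the unhindered terminal alkene (the electron-poor Z-enoate is inert), and the B-alkyl Suzuki–Miyaura coupling replaces the triflate with retention, so the tether ends up trans to C8 and the methyl cis.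

Step 13
Reactants: 17 dimethyl (2Z,4S)-4-[(4E)-5-{(3S)-5-[(tert-butyldimethylsilyl)oxy]-3-methylpentyl}-4-methyl-6-[(trimethylsilyl)methyl]hepta-4,6-dien-1-yl]-4-methylpent-2-enedioate
Product: 18 (2Z,4S)-4-[(4E)-5-{(3S)-5-[(tert-butyldimethylsilyl)oxy]-3-methylpentyl}-4-methyl-6-[(trimethylsilyl)methyl]hepta-4,6-dien-1-yl]-4-methylpent-2-enedioic acid
Conditions: LiOH·H2O (10 equiv), THF/MeOH/H2O, 50 °C; then cold 1 M HCl to pH 3
Reagents that add atoms: lithium hydroxide, [Li+].[OH-]
Why: Saponification of both methyl esters (the neopentyl one needs warming); the Z geometry should survive because there is no enolisable position and the enoate carboxylate resists conjugate addition, and the allylsilane and silyl ether are base-stable.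

Step 14
Reactants: 18 (2Z,4S)-4-[(4E)-5-{(3S)-5-[(tert-butyldimethylsilyl)oxy]-3-methylpentyl}-4-methyl-6-[(trimethylsilyl)methyl]hepta-4,6-dien-1-yl]-4-methylpent-2-enedioic acid
Product: 20 6β-carboxy-15-[(tert-butyldimethylsilyl)oxy]-17-(trimethylsilyl)labd-8-en-19-oic acid cyclic 6',19-anhydride (5α-H; 10β-CH3; trans-decalin), via glutaconic anhydride 19 (not isolated)
Conditions: DCC (1.1 equiv), CH2Cl2, 0 °C → rt, filter, evaporate; then toluene (0.005 M), BHT, 140 °C, sealed tube
Reagents that add atoms: none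
Why: Cyclodehydration of the (Z)-diacid gives the non-enolisable glutaconic anhydride 19, whose C5=C6 bond, activated by the C6' carbonyl, should add suprafacially to the C7=C8–C9=C10 diene in a thermal, concerted but asynchronous [4+2] cycloaddition (an intramolecular Diels–Alder reaction of a 1,7,9-decatriene; the closest known cases are intramolecular Diels–Alder reactions of cycloalkenone and butenolide dienophiles tethered through their γ-carbon, and Diels–Alder reactions of 2-(silylmethyl)butadienes). Ring A closes in the fused mode through the three-carbon tether C1–C3 by C5–C10 bonding (six-membered, chair-like), and ring B is the new cyclohexene closed by C5–C10 and C6–C7. Because the anhydride ring holds C19 in the plane of the dienophile and the tether leaves C4 perpendicular to that plane, the diene can only reach the face of C5=C6 that carries C3, which fixes C5 (and the transient C6 centre) relative to C4 with C19 on the side opposite H5, that is axial and cis to C20 as in the target. C10 is set by the exo (anhydride-out) transition state, which gives the trans ring fusion; it should be preferred because the endo alternative forces the C9 side chain against the quaternary C4, whereas the exo mode only places the C10 methyl over C19. The (E) geometry of C9=C10 puts the tether outside and the methyl inside so that the methyl becomes angular, and the one selectivity the step still needs is exo over endo, which the C9 substituent and the quaternary C4 secure. The silylmethyl group raises the diene HOMO and survives the neutral thermal conditions, with BHT and base-washed glassware guarding against polymerisation and premature protodesilylation.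

Step 15
Reactants: 20 6β-carboxy-15-[(tert-butyldimethylsilyl)oxy]-17-(trimethylsilyl)labd-8-en-19-oic acid cyclic 6',19-anhydride
Product: 22 15-[(tert-butyldimethylsilyl)oxy]-17-(trimethylsilyl)labd-8-en-19-oic acid, via tert-butyl perester 21 (not isolated)
Conditions: t-BuOOH (in decane), Et3N, DMAP (cat.), CH2Cl2, 0 °C → rt; NaH2PO4 wash, evaporate below 30 °C; then 1,4-cyclohexadiene/benzene, 100 °C, sealed tube
Reagents that add atoms: none
Why: tert-Butyl hydroperoxide should open the anhydride at the less hindered C6' carbonyl (C19 is neopentyl) and cannot be expelled again, and thermolysis of the secondary perester (perester decarboxylation: O–O/C–C scission, loss of CO2, hydrogen transfer from cyclohexadiene to the C6 radical) removes the temporary carbon and frees the C19 acid.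

Step 16
Reactants: 22 15-[(tert-butyldimethylsilyl)oxy]-17-(trimethylsilyl)labd-8-en-19-oic acid
Product: 23 imbricatolic acid [(4S,5R,9S,10R,13S)-15-hydroxylabd-8(17)-en-19-oic acid]
Conditions: TsOH·H2O (0.3 equiv), MeOH/CH2Cl2 (1:1), 0 °C → rt, short reaction time; NaHCO3 quench
Reagents that add atoms: none
Why: Protodesilylation of the allylsilane (SE2') should protonate C9 axially from the α-face, anti to the C10 methyl, to give 9α-H, and loss of silicon from the β-silyl cation gives the exocyclic C8=C17 alkene; the same acid methanolyses the TBS ether.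

Step 17
Reactants: 23 imbricatolic acid
Product: 24 15-(formyloxy)labd-8(17)-en-19-oic acid (target, CNP0494097.1)
Conditions: HCO2CH2CF3 (excess), 65 °C
Reagents that add atoms: 2,2,2-trifluoroethyl formate, O=COCC(F)(F)F
Why: Neutral transfer formylation of the primary alcohol; the hindered axial carboxylic acid and the exocyclic alkene should be untouched.

**Compound list**
1 | (S)-citronellol [(3S)-3,7-dimethyloct-6-en-1-ol] | CC(C)=CCC[C@H](C)CCO | starting material
2 | tert-butyl{[(3S)-3,7-dimethyloct-6-en-1-yl]oxy}dimethylsilane | CC(C)=CCC[C@H](C)CCO[Si](C)(C)C(C)(C)C | intermediate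
3 | (4S)-6-[(tert-butyldimethylsilyl)oxy]-4-methylhexanoic acid | OC(=O)CC[C@H](C)CCO[Si](C)(C)C(C)(C)C | intermediate
4 | tert-butyl{[(3R)-5-iodo-3-methylpentyl]oxy}dimethylsilane | ICC[C@H](C)CCO[Si](C)(C)C(C)(C)C | intermediate
5 | methyl acetoacetate | CC(=O)CC(=O)OC | starting material
6 | methyl (5S)-2-acetyl-7-[(tert-butyldimethylsilyl)oxy]-5-methylheptanoate (C2 epimers) | COC(=O)C(CC[C@H](C)CCO[Si](C)(C)C(C)(C)C)C(C)=O | intermediate
7 | methyl (2E)-2-{(3S)-5-[(tert-butyldimethylsilyl)oxy]-3-methylpentyl}-3-{[(trifluoromethyl)sulfonyl]oxy}but-2-enoate | C/C(OS(=O)(=O)C(F)(F)F)=C(\C(=O)OC)CC[C@H](C)CCO[Si](C)(C)C(C)(C)C | intermediate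
8 | (2E)-3-{(3S)-5-[(tert-butyldimethylsilyl)oxy]-3-methylpentyl}-4-hydroxy-5-(trimethylsilyl)-4-[(trimethylsilyl)methyl]pent-2-en-2-yl trifluoromethanesulfonate | C/C(OS(=O)(=O)C(F)(F)F)=C(\C(O)(C[Si](C)(C)C)C[Si](C)(C)C)CC[C@H](C)CCO[Si](C)(C)C(C)(C)C | intermediate
9 | (2E)-3-{(3S)-5-[(tert-butyldimethylsilyl)oxy]-3-methylpentyl}-4-[(trimethylsilyl)methyl]penta-2,4-dien-2-yl trifluoromethanesulfonate | C/C(OS(=O)(=O)C(F)(F)F)=C(\C(=C)C[Si](C)(C)C)CC[C@H](C)CCO[Si](C)(C)C(C)(C)C | intermediate
10 | dimethyl (S)-malate | COC(=O)[C@@H](O)CC(=O)OC | starting material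
11 | dimethyl (2S,3R)-2-hydroxy-3-(prop-2-en-1-yl)butanedioate | COC(=O)[C@@H](O)[C@@H](CC=C)C(=O)OC | intermediate
12 | dimethyl (2S,3S)-2-hydroxy-3-methyl-3-(prop-2-en-1-yl)butanedioate | COC(=O)[C@@H](O)[C@](C)(CC=C)C(=O)OC | intermediate
13 | (2S,3S)-2-hydroxy-3-(methoxycarbonyl)-3-methylhex-5-enoic acid | OC(=O)[C@@H](O)[C@](C)(CC=C)C(=O)OC | intermediate
14 | methyl (2S)-2-formyl-2-methylpent-4-enoate | C=CC[C@](C=O)(C)C(=O)OC | intermediate
15 | dimethyl (2Z,4S)-4-methyl-4-(prop-2-en-1-yl)pent-2-enedioate | C=CC[C@](/C=C\C(=O)OC)(C)C(=O)OC | intermediate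
16 | dimethyl (2Z,4S)-4-[3-(9-borabicyclo[3.3.1]nonan-9-yl)propyl]-4-methylpent-2-enedioate | C(CC[C@](/C=C\C(=O)OC)(C)C(=O)OC)B1C2CCCC1CCC2 | intermediate
17 | dimethyl (2Z,4S)-4-[(4E)-5-{(3S)-5-[(tert-butyldimethylsilyl)oxy]-3-methylpentyl}-4-methyl-6-[(trimethylsilyl)methyl]hepta-4,6-dien-1-yl]-4-methylpent-2-enedioate | C(/C(C)=C(\CC[C@H](C)CCO[Si](C)(C)C(C)(C)C)C(=C)C[Si](C)(C)C)CC[C@](/C=C\C(=O)OC)(C)C(=O)OC | intermediate
18 | (2Z,4S)-4-[(4E)-5-{(3S)-5-[(tert-butyldimethylsilyl)oxy]-3-methylpentyl}-4-methyl-6-[(trimethylsilyl)methyl]hepta-4,6-dien-1-yl]-4-methylpent-2-enedioic acid | C(/C(C)=C(\CC[C@H](C)CCO[Si](C)(C)C(C)(C)C)C(=C)C[Si](C)(C)C)CC[C@](/C=C\C(=O)O)(C)C(=O)O | intermediate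
19 | (3S)-3-[(4E)-5-{(3S)-5-[(tert-butyldimethylsilyl)oxy]-3-methylpentyl}-4-methyl-6-[(trimethylsilyl)methyl]hepta-4,6-dien-1-yl]-3-methyl-2H-pyran-2,6(3H)-dione | C(/C(C)=C(\CC[C@H](C)CCO[Si](C)(C)C(C)(C)C)C(=C)C[Si](C)(C)C)CC[C@@]1(C)C=CC(=O)OC1=O | intermediate
20 | 6β-carboxy-15-[(tert-butyldimethylsilyl)oxy]-17-(trimethylsilyl)labd-8-en-19-oic acid cyclic 6',19-anhydride (18-CH3 α, C19 β, 5α-H, C6' β, 10β-CH3) | C[Si](C)(C)CC1=C(CC[C@H](C)CCO[Si](C)(C)C(C)(C)C)[C@@]2(C)CCC[C@]3(C)C(=O)OC(=O)[C@H](C1)[C@H]23 | intermediate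
21 | 6β-[(tert-butylperoxy)carbonyl]-15-[(tert-butyldimethylsilyl)oxy]-17-(trimethylsilyl)labd-8-en-19-oic acid | C[Si](C)(C)CC1=C(CC[C@H](C)CCO[Si](C)(C)C(C)(C)C)[C@@]2(C)CCC[C@](C)(C(=O)O)[C@@H]2[C@@H](C1)C(=O)OOC(C)(C)C | intermediate
22 | 15-[(tert-butyldimethylsilyl)oxy]-17-(trimethylsilyl)labd-8-en-19-oic acid (5α-H, 10β-CH3, 19-acid β) | C[Si](C)(C)CC1=C(CC[C@H](C)CCO[Si](C)(C)C(C)(C)C)[C@@]2(C)CCC[C@](C)(C(=O)O)[C@@H]2CC1 | intermediate
23 | imbricatolic acid [(4S,5R,9S,10R,13S)-15-hydroxylabd-8(17)-en-19-oic acid] | C=C1CC[C@@H]2[C@](C)(CCC[C@]2(C)C(=O)O)[C@H]1CC[C@H](C)CCO | intermediate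
24 | (4S,5R,9S,10R,13S)-15-(formyloxy)labd-8(17)-en-19-oic acid | C=C1CC[C@@H]2[C@](C)(CCC[C@]2(C)C(=O)O)[C@H]1CC[C@H](C)CCOC=O | target

**Step count:** 17 steps in total. The longest linear sequence is 12 steps (steps 1–6, then 12–17).

**Steps most likely to fail**

Step 14. The endo mode (cis ring fusion) may compete with the required exo mode, or the hindered C5–C10 bond may form so slowly that [1,5]-hydrogen shift in the diene or protodesilylation takes over. The fallback abandons the temporary ring and uses an acyclic (E)-dienophile with a traceless sulfone. It sets out from aldehyde 14 and triflate 9 and returns at 22. Horner–Wadsworth–Emmons reaction of 14 with diethyl (phenylsulfonylmethyl)phosphonate (NaH, THF) gives methyl (2S)-2-methyl-2-[(E)-2-(phenylsulfonyl)ethenyl]pent-4-enoate F1. Hydroboration with 9-BBN-H and Suzuki–Miyaura coupling with 9 gives the triene sulfone F2. Heating in toluene at 160 °C should give the trans-fused 6α-phenylsulfonyl cycloadduct F3 through the sulfone-endo transition state; here the facial preference rests only on the ester rather than the methyl taking the axial site opposite the C10 methyl, so the other facial diastereomer would have to be separated. Na(Hg) in buffered MeOH removes the sulfone to give methyl ester F4, and n-PrSLi in HMPA demethylates the hindered ester to 22.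

Step 6. The organocerium reagent may attack the sulfonyl group, or add–eliminate at C10, so that the triflate is lost before the ester has reacted twice. The fallback builds the allylsilane one carbon at a time. It sets out from 7 and returns at 9. DIBAL-H at −78 °C gives allylic alcohol F5, MnO2 gives enal F6, Me3SiCH2MgCl at −78 °C gives β-hydroxysilane F7, Dess–Martin periodinane (NaHCO3) gives β-silyl ketone F8, and Wittig methylenation (Ph3P=CH2, THF, −78 → 0 °C) gives 9.

Step 15. The hindered anhydride may open slowly or at the wrong carbonyl, and cage recombination or allylic hydrogen abstraction may erode the perester thermolysis. The fallback differentiates the two carboxyls by ester hydrolysis rates and uses a Barton decarboxylation. It sets out from 20 and returns at 22. Aqueous LiOH opens 20 to diacid F9; allyl bromide and Cs2CO3 in DMF give diallyl ester F10; LiOH (1 equiv) cleaves only the less hindered C6' ester to give acid F11; DCC and N-hydroxypyridine-2-thione followed by t-BuSH under visible light give the decarboxylated allyl ester F12; Pd(PPh3)4 and morpholine release 22.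

Further compounds
F1 | step 14 | methyl (2S)-2-methyl-2-[(E)-2-(phenylsulfonyl)ethenyl]pent-4-enoate | C=CC[C@](/C=C/S(=O)(=O)c1ccccc1)(C)C(=O)OC
F2 | step 14 | methyl (2S)-2-[(4E)-5-{(3S)-5-[(tert-butyldimethylsilyl)oxy]-3-methylpentyl}-4-methyl-6-[(trimethylsilyl)methyl]hepta-4,6-dien-1-yl]-2-methyl-4-(phenylsulfonyl)but-3-enoate (3E) | C(/C(C)=C(\CC[C@H](C)CCO[Si](C)(C)C(C)(C)C)C(=C)C[Si](C)(C)C)CC[C@](/C=C/S(=O)(=O)c1ccccc1)(C)C(=O)OC
F3 | step 14 | methyl 15-[(tert-butyldimethylsilyl)oxy]-6α-(phenylsulfonyl)-17-(trimethylsilyl)labd-8-en-19-oate | C[Si](C)(C)CC1=C(CC[C@H](C)CCO[Si](C)(C)C(C)(C)C)[C@@]2(C)CCC[C@](C)(C(=O)OC)[C@@H]2[C@H](C1)S(=O)(=O)c1ccccc1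
F4 | step 14 | methyl 15-[(tert-butyldimethylsilyl)oxy]-17-(trimethylsilyl)labd-8-en-19-oate | C[Si](C)(C)CC1=C(CC[C@H](C)CCO[Si](C)(C)C(C)(C)C)[C@@]2(C)CCC[C@](C)(C(=O)OC)[C@@H]2CC1
F5 | step 6 | (2E)-3-{(3S)-5-[(tert-butyldimethylsilyl)oxy]-3-methylpentyl}-4-hydroxybut-2-en-2-yl trifluoromethanesulfonate | C/C(OS(=O)(=O)C(F)(F)F)=C(\CO)CC[C@H](C)CCO[Si](C)(C)C(C)(C)C
F6 | step 6 | (2E)-3-{(3S)-5-[(tert-butyldimethylsilyl)oxy]-3-methylpentyl}-4-oxobut-2-en-2-yl trifluoromethanesulfonate | C/C(OS(=O)(=O)C(F)(F)F)=C(\C=O)CC[C@H](C)CCO[Si](C)(C)C(C)(C)C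
F7 | step 6 | (2E)-3-{(3S)-5-[(tert-butyldimethylsilyl)oxy]-3-methylpentyl}-4-hydroxy-5-(trimethylsilyl)pent-2-en-2-yl trifluoromethanesulfonate | C/C(OS(=O)(=O)C(F)(F)F)=C(\C(O)C[Si](C)(C)C)CC[C@H](C)CCO[Si](C)(C)C(C)(C)C
F8 | step 6 | (2E)-3-{(3S)-5-[(tert-butyldimethylsilyl)oxy]-3-methylpentyl}-4-oxo-5-(trimethylsilyl)pent-2-en-2-yl trifluoromethanesulfonate | C/C(OS(=O)(=O)C(F)(F)F)=C(\C(=O)C[Si](C)(C)C)CC[C@H](C)CCO[Si](C)(C)C(C)(C)C
F9 | step 15 | 6β-carboxy-15-[(tert-butyldimethylsilyl)oxy]-17-(trimethylsilyl)labd-8-en-19-oic acid | C[Si](C)(C)CC1=C(CC[C@H](C)CCO[Si](C)(C)C(C)(C)C)[C@@]2(C)CCC[C@](C)(C(=O)O)[C@@H]2[C@@H](C1)C(=O)O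
F10 | step 15 | diallyl diester of F9 (allyl 6β-[(allyloxy)carbonyl]-15-[(tert-butyldimethylsilyl)oxy]-17-(trimethylsilyl)labd-8-en-19-oate) | C[Si](C)(C)CC1=C(CC[C@H](C)CCO[Si](C)(C)C(C)(C)C)[C@@]2(C)CCC[C@](C)(C(=O)OCC=C)[C@@H]2[C@@H](C1)C(=O)OCC=C
F11 | step 15 | 19-allyl ester 6β-carboxylic acid (allyl 6β-carboxy-15-[(tert-butyldimethylsilyl)oxy]-17-(trimethylsilyl)labd-8-en-19-oate) | C[Si](C)(C)CC1=C(CC[C@H](C)CCO[Si](C)(C)C(C)(C)C)[C@@]2(C)CCC[C@](C)(C(=O)OCC=C)[C@@H]2[C@@H](C1)C(=O)O
F12 | step 15 | allyl 15-[(tert-butyldimethylsilyl)oxy]-17-(trimethylsilyl)labd-8-en-19-oate | C[Si](C)(C)CC1=C(CC[C@H](C)CCO[Si](C)(C)C(C)(C)C)[C@@]2(C)CCC[C@](C)(C(=O)OCC=C)[C@@H]2CC1
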